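Count the reagent before reading the clock. The grey flask is the one asked about, and the blue run is the same recipe made cooler.

all flasks: substrate 0.25 M; solid reagent 0.325 M
- grey: temperature 110 °C; the very flask that is asked about, followed so far
- blue: temperature 95 °C; run made earlier
- flask: temperature 110 °C; time 8.0 d

- grey (time / h: tris adduct / %, substrate / %): 25.0: 17.8, 31.8; 50.0: 22.4, 26.4; 72.0: 23.3, 25.7; 96.0: 23.2, 26.3; 120: 22.0, 26.2
- blue (time / h: tris adduct / %, substrate / %): 48.0: 12.0, 34.2; 96.0: 17.8, 26.1; 144: 20.7, 24.4; 192: 20.7, 22.8; 240: 20.6, 23.7

(each reading ± 0.5 percentage points)

- given per volume of solution although it is solid: solid reagent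
- what is taken out of tris adduct is counted as made
- at the start none of the solid reagent is in solution
- additions bring no volume worth counting

- oak: at 8.0 d raise the temperature by 25 K, then wait 8.0 d
- larch: at 8.0 d add substrate, 50.0% of the amount charged, then wait 8.0 d
- alder: change nothing and wait 8.0 d more
- maple: at 8.0 d take out 90% of the tris adduct then present, then wait 8.0 d

- tris adduct, in percent of the substrate first charged, at 8.0 d
- the remedy with the largest gain of tris adduct, or "none" below 2 percentage points (oak / larch / alder / maple / none)
- tris adduct present, with what was taken out counted in, in percent of the substrate first charged, after oak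
- tris adduct present, with what was taken out counted in, in percent of the substrate first charged, after alder

We read one unit of reagent on substrate as first product, two as double product and 3 as tris adduct, and the charge offers 1.30 equivalents per substrate. We carry one quantity, which at 96.0 h in the grey run is 0.0990 equivalents: the spare reagent, meaning the charge less the least that the readings can have used, with each tris adduct counted as 3 units and every other reacted substrate as one.

Now the grey run in slow motion. At the start none of the solid reagent is in solution, and addition begins as it dissolves. By 25.0 h substrate has dropped to 31.8% and tris adduct has reached 17.8%, which gives a spare reagent of 0.262 equivalents. At 50.0 h the spare reagent is 0.116 equivalents, so it has lost more in this stretch than it loses from there to 96.0 h. At the end, from 72.0 h to 120 h, tris adduct reads 23.3%, 23.2% and 22.0% and substrate reads 25.7%, 26.3% and 26.2%, with a scatter of 0.5 percentage points, so tris adduct shows no rise and substrate no fall.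

The spare figure is a ceiling, read with the scatter of the readings. It reaches zero if double product holds 9.90% of the charged substrate, which is less than the 50.5% not accounted for by substrate or tris adduct. So we take the solid reagent as the limiting reagent. The options bring heat, substrate or time, or take out tris adduct, and reagent is not among them. We commit to the mean of the last 3 readings, 22.8%, and to no useful option.

The forecast gives 22.8% now, 23.3% after oak, 22.8% after alder and none as the best remedy, reasoning that “the reagent may simply be spent”.

The flask gives 22.6%, with 22.6% after oak, 22.6% after alder and none as the best remedy.

    partner + first product → double product (k = 8.20 × 10⁻⁵ L mol⁻¹ s⁻¹, Ea = 91.0 kJ mol⁻¹)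
    substrate + partner → first product (k = 1.00 × 10⁻⁴ L mol⁻¹ s⁻¹, Ea = 77.0 kJ mol⁻¹)
    solid reagent ⇌ partner, rate k3*(cs3 - [partner]) while solid is left; crystals form when [partner] > cs3 (solubility = 0.250 M, k = 6.60 × 10⁻⁴ s⁻¹)
    partner + double product → tris adduct (k = 2.70 × 10⁻⁴ L mol⁻¹ s⁻¹, Ea = 96.0 kJ mol⁻¹)
    (constants at 110 °C)

At 192 h the grey flask holds solid reagent 0%, dissolved partner 5.48 × 10⁻⁸ M and double product 11.3%. With 0.81 M of solid reagent instead, a neighbouring flask ends at tris adduct 99.2% and substrate 0.031%. Its spare reagent comes to 0.257 equivalents, or 0.0642 M, and its partner stands at 0.0636 M.

(The earlier runs and the new flask stem from a simulated flask with constants of no real substance.)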